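All runs stem from a simulated flask for substances that don't exist; the scatter is artificial.

I began in a one-step world, where target at a fixed time follows the starting material charged in direct proportion.

| flask | starting material | coupling partner | target | time |
|---|---|---|---|---|
| eta | 0.300 M | 0.330 M |  |  |
| gamma | 0.150 M | 0.180 M |  |  |
| epsilon | 0.300 M | 0.330 M | 0.150 M |  |
| delta | 0.600 M | 0.330 M |  |  |
| alpha | 1.40 M | 0.330 M |  | 44 min |

| run | time / min | [target] / M |
|---|---|---|
| eta run | 1.6 | 0.0027 |
| eta run | 4.8 | 0.0093 |
| eta run | 9.2 | 0.0247 |
| eta run | 15 | 0.0430 |
| eta run | 21 | 0.0532 |
| eta run | 28 | 0.0630 |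
| eta run | 36 | 0.0715 |
| eta run | 44 | 0.0735 |
| gamma run | 1.6 | 3 × 10⁻⁴ |
| gamma run | 4.8 | 0.0036 |
| gamma run | 9.2 | 0.0080 |
| gamma run | 15 | 0.0162 |
| gamma run | 21 | 0.0205 |
| gamma run | 28 | 0.0267 |
| gamma run | 36 | 0.0280 |
| gamma run | 44 | 0.0309 |
| epsilon run | 1.6 | 0.1487 |
| epsilon run | 4.8 | 0.1529 |
| epsilon run | 9.2 | 0.1627 |
| epsilon run | 15 | 0.1718 |
| epsilon run | 21 | 0.1794 |
| epsilon run | 28 | 0.1810 |
| epsilon run | 36 | 0.1789 |
| epsilon run | 44 | 0.1743 |
| delta run | 1.6 | 0.0028 |
| delta run | 4.8 | 0.0192 |
| delta run | 9.2 | 0.0470 |
| delta run | 15 | 0.0802 |
| delta run | 21 | 0.1037 |
| delta run | 28 | 0.1213 |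
| delta run | 36 | 0.1344 |
| delta run | 44 | 0.1406 |

(each reading ± 9 × 10⁻⁴ M)

- Overall: starting material + coupling partner -> target.
- Constant volume, constant temperature.
- A reading of a species includes what of it is bound.
- "The second partner" is coupling partner.
- An order is taken over about fifteen percent of the charge, up and down.

1. how the opening rate goes with [starting material] round the charge of the eta run: the exponent of the rate at two percent of starting material gone to target (one fixed amount of target, the same in the runs compared)
2. how the opening rate goes with [coupling partner] round the charge of the eta run: the exponent of the rate at two percent of starting material gone to target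
3. target in the alpha run at 44 min, as a share of the starting material charged

The eta run read 0.0735 M at 44 min from 0.300 M of starting material. Scaled to the 1.40 M of the alpha run, that gave 0.343 M. This is more than the 0.330 M of coupling partner charged, and each target takes one partner. So proportion failed as a forecast for the alpha run, where coupling partner is the limiting reagent.

I went to logarithms. The delta and eta runs share a partner charge, and delta has twice the starting material, so their last readings gave n = 0.936. I call n the charge slope: the powers of ten of target gained at that time per power of ten of starting material charged, with partner held fixed. Carried up from delta, n gave 0.311 M in the alpha run. The gamma run, once n was taken out, gave a partner slope b = 0.359.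

The weak link was this: 0.311 M leaves 0.0190 M of partner outside target, but delta ended with 0.189 M, counting one partner per target read. So I supposed the alpha run ended with 0.0947 M of partner outside target, half of the delta figure, which means 0.235 M of target. Through b, that halving multiplies target by 0.780, giving 0.242 M. I committed to 17.3% of the starting material, with n and b as stand-ins for the two orders.

The forecast gave 16% (12.5% to 20%), with orders of 0.95 in starting material and 0.6 in coupling partner. Its ground for the first: “Delta/eta stays near 1.9–2.0 throughout, so the order in starting material is about 0.95.”

The alpha run gave 17.2% at 44 min, and the flask ran by these steps: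

    starting material → intermediate (0.03834 /min)
    intermediate + coupling partner → target (1.782 /M/min)
    intermediate → side product (0.1698 /min)
    target → decomposed product (0.009180 /min)
    2 coupling partner ⇌ idle reagent dimer, settled at all times (26.40 /M)

That share of the alpha charge is 0.240 M of target. The opening orders came out at 0.72 in starting material and 0.33 in coupling partner, below the forecast's 0.95 and 0.6. From delta to alpha the charge slope read 0.632, less than the n of 0.936.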